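(The numbers of this flask were drawn at random within sensible limits; the result is computed.)

The starting complex, followed here as M, leaves by exchange with incoming ligand, X, or by pairing with itself, and what you want to know is how much reaches side product.

    starting complex + incoming ligand ⇌ leaving ligand + complex with one exchanged (K1 = 3.5, k1 = 0.0043 L mol⁻¹ s⁻¹)
    complex with one exchanged + incoming ligand ⇌ leaving ligand + complex with two exchanged (K2 = 45, k2 = 9.6 × 10⁻⁴ L mol⁻¹ s⁻¹)
    complex with one exchanged → side product (k3 = 7.5 × 10⁻⁴ s⁻¹)
    complex with two exchanged ⇌ isomer of the product (K4 = 5.8, k4 = 1.2 × 10⁻⁶ s⁻¹)
    2 starting complex → self-condensation product (k5 = 0.0033 L mol⁻¹ s⁻¹)

in all of them: leaving ligand 0.100 M; time 12 h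

|  | starting complex | incoming ligand | remark |
|---|---|---|---|
| winter | 0.050 M (fed, over 5.0 h) | 0.0750 M | all else is in the flask from the start; the feed brings no volume worth counting |
| autumn | 0.050 M | 0.0750 M | everything together at the start |
| dawn | 0.050 M | 0.0750 M (in portions, 3, over 5.0 h) | first portion at the start, last at 5.0 h |
| summer | 0.050 M (fed, over 30 min) | 0.0750 M | all else is in the flask from the start; the feed brings no volume worth counting |
| dusk | 0.050 M | 0.0750 M (fed, over 5.0 h) | all else is in the flask from the start; the feed brings no volume worth counting |

- percent here means starting complex units held: one self-condensation product counts as two
- a doubled species enters its step squared and goes two at a time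
- run time (winter): 12 h

* the flask with the highest amount of side product, in percent of the starting complex charged ("all alike" if they lie within 1.5 percentage points) (winter / autumn / dawn / summer / dusk / all alike)
* final side product, as a percentage of the starting complex charged, in winter
* final side product, as a percentage of the starting complex charged, in autumn
* final side product, as a percentage of the starting complex charged, in dawn
* final side product, as a percentage of the starting complex charged, in summer
* final side product, as a percentage of the starting complex charged, in dusk

I reckon winter, the slow feed of starting complex, by hand.

1. Let A be the first-step rate constant times [X], a pseudo-first-order constant for M. Let B be 2 times the self-condensation constant. Exchange then uses M at A[M] and self-condensation at B[M]². Their ratio, s = A/(B[M]), is the split number. With the full charges together it is 0.977, so the two exits start about even.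

2. In winter M comes in over 5.0 h, so the reckoning needs the level of M in that flask. If M stays steady, the feed rate, charge over feed time, equals A[M] + B[M]². With X at its charge, this gives [M] = 0.00747 M. M adjusts with a half-life of about 0.457 h, shorter than the feed, so the steady picture can be used.

3. The share of M going by exchange is A[M] over the feed rate, 86.7%.

4. Complex with one exchanged goes mostly to side product. The second exchange is the small correction, its forward rate with X at its charge over the side-product rate being 9.60%. Taking that off gives 78.4% side product.

5. The weak link is X, which does not stay at its charge. Over the feed its mean is nearer 0.0533 M. Repeating the steps with this value gives [M] = 0.00951 M and 3.65, the split number of the winter flask during its feed. The exchange share is then 78.5%, and side product is 73.1%. This leaves out the way back of the first step and the M still present when the feed stops.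

The forecast names winter as highest, with 71% there, 56% in autumn, 35% in dawn, 61% in summer and 26% in dusk. Its ground is that “slowly feeding the starting complex helps most”. My winter figure stands above its figure.

The flasks end at 73.2% in winter, 58.5% in autumn, 37.5% in dawn, 61.5% in summer and 29.1% in dusk, so winter holds the most side product. In winter at 3.32 h, the forward use of starting complex by exchange stands at 3.7 times its use by self-condensation, beside the split number 3.65 reckoned for the feed. In the winter neighbour with 0.13 M of incoming ligand, a mean incoming ligand of 0.110 M gives a split number of 13.2 and 79.8% side product, and that flask holds 81.4% at 12.0 h.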